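**Retrosynthetic overview**
1. Eudesmane numbering is used: C4 carries the aryl ether oxygen and a methyl group, C5 and C10 are the ring-fusion atoms, C7 carries the 2-hydroxypropan-2-yl group (C11); ring A = C1–C5/C10, ring B = C5–C10.
2. Late disconnections: the biaryl bond (Suzuki–Miyaura), the allyl C–C bond of the ether ring (benzylic Stille), the C11–OH bond (hydration of an isopropenyl group) and the C4–O–aryl bond (SNAr of the C4 alkoxide on 3-bromo-4-fluorobenzaldehyde).
3. Ring B is closed last, at C8–C9, from the monocyclic ring-A alcohol 5, in which C9 is still one of two methyl groups on C10 and C8 is the CH2 terminus of an α-methylene ketone attached through C6 to C5.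
4. Enabling feature: on ring A the C4 oxygen and the C10–C9 bond are cis and 1,3-related across C5, so a C4 alkoxyl radical can reach only the methyl group that must become C9. This creates the C10 quaternary stereocentre, and C5, already trans to the oxygen, enforces the trans ring fusion.
5. Ring A (C4, C5) is made first by asymmetric proton-initiated cyclization of (E)-geranylacetone to a bicyclic enol ether whose dihydropyran ring is temporary. Order of ring formation: ring A, ring B, then attachment and completion of the two arene rings.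

Key step: step 3

Remark: (E)-geranylacetone, 3-bromo-4-fluorobenzaldehyde and 2-allyl-4-bromophenol are taken as commercial; in step 1 the antipode of the catalyst that leads to the (4aR,8aR) series is used.

**Step 1**
Reactants: 1 (5E)-6,10-dimethylundeca-5,9-dien-2-one (geranylacetone)
Product: 2 (4aR,8aR)-2,5,5,8a-tetramethyl-4a,5,6,7,8,8a-hexahydro-4H-chromene
Conditions: chiral IDPi Brønsted acid (BINOL-derived N-triflyl imidodiphosphorimidate, 2 mol%), perfluoro-tert-butanol/CH2Cl2, −40 °C; Et3N quench
Reagents that add atoms: none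
Why: Catalytic asymmetric proton-initiated cation–olefin cyclization: protonation of the terminal alkene inside the confined chiral ion pair triggers chair-like anti addition across the (E)-configured central alkene, the ketone oxygen captures the tertiary cation at C4 and proton loss gives the enol ether, so the alkene geometry fixes the trans relationship of the C4 oxygen and the C5 side chain and the catalyst fixes their absolute configuration.

**Step 2**
Reactants: 2 (4aR,8aR)-2,5,5,8a-tetramethyl-4a,5,6,7,8,8a-hexahydro-4H-chromene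
Product: 5 4-[(1R,2R)-2-hydroxy-2,6,6-trimethylcyclohexyl]-3-methylidenebutan-2-one, via Mannich base 3 (not isolated), via methiodide 4 (not isolated)
Conditions: [CH2=NMe2]I, CH2Cl2, 0 to 25 °C; aq. NaHCO3; MeI, acetone, 25 °C; NaHCO3, CH2Cl2/H2O, 25 °C
Reagents that add atoms: dimethylmethylideneammonium iodide, C=[N+](C)C.[I-]; water, O
Why: The enol ether acts as a regiodefined enol equivalent in a Mannich reaction at C7 only, hydrolysis of the resulting oxocarbenium ion opens the temporary dihydropyran ring to the C4 tertiary alcohol and the ketone, and quaternization followed by E1cB elimination of trimethylamine installs the C7=C8 methylene group without touching a stereocentre.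

**Step 3**
Reactants: 5 4-[(1R,2R)-2-hydroxy-2,6,6-trimethylcyclohexyl]-3-methylidenebutan-2-one
Product: 7 1-[(2R,4aR,8R,8aR)-8-hydroxy-4a,8-dimethyldecahydronaphthalen-2-yl]ethan-1-one, via axial-acetyl epimer 6 (not isolated)
Conditions: CeCl3 (5 mol%), Bu4NCl (15 mol%), MeCN/PhCF3, high dilution, degassed, 400 nm LEDs, 0 °C; then K2CO3, MeOH, 25 °C
Reagents that add atoms: none
Why: Proposed new method: light-induced homolysis of the tetravalent cerium alkoxide of the C4 hydroxyl (ligand-to-metal charge transfer) should give the C4 alkoxyl radical, which in the chair with O4 axial abstracts a hydrogen atom from the syn-axial methyl group on C10 (1,5-hydrogen transfer, six-membered transition state); after ring inversion the primary C9 radical adds to C8, the CH2 terminus of the α-methylene ketone, and the C7 α-keto radical is reduced by trivalent cerium and protonated, so the step is a redox-neutral isomerization. The closest known reactions are the δ-C–H alkylation of alcohols through alkoxyl-radical 1,5-hydrogen transfer and Giese addition (cerium photocatalysis, sulfenate/stannane chains) and the 6-endo Giese cyclization of alkyl radicals onto 2-substituted enones; joining them so that a gem-dimethyl group is desymmetrized in a ring closure has not been shown. Ring B closes in the 6-endo-trig mode, preferred over 5-exo because the nucleophilic radical attacks the unsubstituted electron-poor carbon and gives a tertiary α-keto radical, and the chair transition state with C6 and C9 both equatorial on ring A leads only to the trans-fused decalin. C10 becomes a stereocentre under control of C4 (only the methyl cis to O4 can be 1,3-diaxial to it, so it becomes C9 and the other stays as the β-methyl), the trans fusion follows from the existing C5 centre, and C7 is set thermodynamically when K2CO3 moves the acetyl group to the equatorial position. The step needs hydrogen transfer to outrun β-scission of the C4–C5 bond and addition of the alkoxyl radical to the enone; the O-axial chair is populated because it removes the 1,3-diaxial methyl/methyl contact and holds a C9 hydrogen within van der Waals contact of the oxygen, the weakly polar medium and low temperature should slow β-scission relative to hydrogen transfer, and high dilution suppresses intermolecular addition.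

**Step 4**
Reactants: 7 1-[(2R,4aR,8R,8aR)-8-hydroxy-4a,8-dimethyldecahydronaphthalen-2-yl]ethan-1-one
Product: 8 (1R,4aR,7R,8aR)-1,4a-dimethyl-7-(prop-1-en-2-yl)decahydronaphthalen-1-ol (selin-11-en-4α-ol)
Conditions: Ph3PCH3Br, KOtBu (excess), THF, 0 to 40 °C
Reagents that add atoms: methyltriphenylphosphonium bromide, C[P+](c1ccccc1)(c1ccccc1)c1ccccc1.[Br-]
Why: Wittig methylenation removes the only enolizable carbonyl group before the strongly basic arylation and provides the alkene from which the C11 carbinol is made in step 6, while C7 stays in its more stable equatorial configuration.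

**Step 5**
Reactants: 8 (1R,4aR,7R,8aR)-1,4a-dimethyl-7-(prop-1-en-2-yl)decahydronaphthalen-1-ol; 9 3-bromo-4-fluorobenzaldehyde
Product: 10 3-bromo-4-{[(1R,4aR,7R,8aR)-1,4a-dimethyl-7-(prop-1-en-2-yl)decahydronaphthalen-1-yl]oxy}benzaldehyde
Conditions: KN(SiMe3)2, THF/DMF, 0 to 25 °C
Reagents that add atoms: none
Why: Nucleophilic aromatic substitution (SNAr, addition–elimination) of the tertiary potassium alkoxide at the fluorine-bearing carbon activated by the para-formyl group; the C4–O bond is not broken, so the C4 configuration is retained.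

**Step 6**
Reactants: 10 3-bromo-4-{[(1R,4aR,7R,8aR)-1,4a-dimethyl-7-(prop-1-en-2-yl)decahydronaphthalen-1-yl]oxy}benzaldehyde
Product: 12 2-[(2R,4aR,8R,8aR)-8-[2-bromo-4-(hydroxymethyl)phenoxy]-4a,8-dimethyldecahydronaphthalen-2-yl]propan-2-ol, via organomercurial acetate 11 (not isolated)
Conditions: Hg(OAc)2, THF/H2O, 25 °C; then NaOH, NaBH4, 0 °C
Reagents that add atoms: water, O
Why: Markovnikov oxymercuration–demercuration of the 1,1-disubstituted alkene gives the tertiary C11 alcohol without acid strong enough to ionize the tertiary aryl ether, and the NaBH4 of the demercuration reduces the aldehyde to the benzylic alcohol in the same operation.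

**Step 7**
Reactants: 12 2-[(2R,4aR,8R,8aR)-8-[2-bromo-4-(hydroxymethyl)phenoxy]-4a,8-dimethyldecahydronaphthalen-2-yl]propan-2-ol
Product: 13 2-[(2R,4aR,8R,8aR)-8-[2-bromo-4-(bromomethyl)phenoxy]-4a,8-dimethyldecahydronaphthalen-2-yl]propan-2-ol
Conditions: CBr4, PPh3, CH2Cl2, 0 °C; used at once
Reagents that add atoms: carbon tetrabromide, BrC(Br)(Br)Br
Why: Appel reaction: the primary benzylic alcohol is brominated at 0 °C while the hindered tertiary C11 alcohol and the aryl bromide are inert.

**Step 8**
Reactants: 13 2-[(2R,4aR,8R,8aR)-8-[2-bromo-4-(bromomethyl)phenoxy]-4a,8-dimethyldecahydronaphthalen-2-yl]propan-2-ol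
Product: 14 2-[(2R,4aR,8R,8aR)-8-[2-bromo-4-(prop-2-en-1-yl)phenoxy]-4a,8-dimethyldecahydronaphthalen-2-yl]propan-2-ol
Conditions: tributyl(vinyl)stannane, Pd2(dba)3 (2.5 mol%), tri(2-furyl)phosphine, THF, 45 °C
Reagents that add atoms: tributyl(vinyl)stannane, C=C[Sn](CCCC)(CCCC)CCCC
Why: Stille coupling at the benzylic C–Br bond, which adds oxidatively to zerovalent palladium under conditions where the hindered, electron-rich aryl bromide does not, builds the allyl group under neutral conditions that do not move the double bond into conjugation.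

**Step 9**
Reactants: 15 2-allyl-4-bromophenol
Product: 16 2-(prop-2-en-1-yl)-4-(4,4,5,5-tetramethyl-1,3,2-dioxaborolan-2-yl)phenol
Conditions: B2pin2, Pd(dppf)Cl2 (3 mol%), KOAc, 1,4-dioxane, 80 °C
Reagents that add atoms: bis(pinacolato)diboron, CC1(C)OB(OC1(C)C)B1OC(C)(C)C(C)(C)O1
Why: Miyaura borylation of the aryl bromide with KOAc, a base too weak to isomerize the allyl group; the free phenol is tolerated.

**Step 10**
Reactants: 14 2-[(2R,4aR,8R,8aR)-8-[2-bromo-4-(prop-2-en-1-yl)phenoxy]-4a,8-dimethyldecahydronaphthalen-2-yl]propan-2-ol; 16 2-(prop-2-en-1-yl)-4-(4,4,5,5-tetramethyl-1,3,2-dioxaborolan-2-yl)phenol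
Product: 17 2-[(2R,4aR,8R,8aR)-8-{[4'-hydroxy-3',5-di(prop-2-en-1-yl)-[1,1'-biphenyl]-2-yl]oxy}-4a,8-dimethyldecahydronaphthalen-2-yl]propan-2-ol (CNP0219722.1)
Conditions: Pd(OAc)2 (5 mol%), SPhos (10 mol%), K3PO4, THF/H2O, 60 °C
Reagents that add atoms: none
Why: Suzuki–Miyaura coupling with a bulky electron-rich biarylphosphine joins the ortho-alkoxy aryl bromide to the unprotected phenol boronate under mild aqueous base, completing the biaryl without a protecting group and without touching a stereocentre.

**Compound list**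
1 | (5E)-6,10-dimethylundeca-5,9-dien-2-one (geranylacetone) | CC(=O)CC/C=C(\C)CCC=C(C)C | starting material
2 | (4aR,8aR)-2,5,5,8a-tetramethyl-4a,5,6,7,8,8a-hexahydro-4H-chromene | O1[C@]2(C)CCCC(C)(C)[C@H]2CC=C1C | intermediate
3 | 3-[(dimethylamino)methyl]-4-[(1R,2R)-2-hydroxy-2,6,6-trimethylcyclohexyl]butan-2-one (Mannich base, both C3 epimers) | O[C@]1(C)CCCC(C)(C)[C@H]1CC(CN(C)C)C(C)=O | intermediate
4 | N-{2-acetyl-3-[(1R,2R)-2-hydroxy-2,6,6-trimethylcyclohexyl]propyl}-N,N,N-trimethylammonium iodide (methiodide) | O[C@]1(C)CCCC(C)(C)[C@H]1CC(C[N+](C)(C)C)C(C)=O.[I-] | intermediate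
5 | 4-[(1R,2R)-2-hydroxy-2,6,6-trimethylcyclohexyl]-3-methylidenebutan-2-one | O[C@]1(C)CCCC(C)(C)[C@H]1CC(=C)C(C)=O | intermediate
6 | 1-[(2S,4aR,8R,8aR)-8-hydroxy-4a,8-dimethyldecahydronaphthalen-2-yl]ethan-1-one (axial acetyl) | O[C@]1(C)CCC[C@]2(C)CC[C@H](C(C)=O)C[C@H]21 | intermediate
7 | 1-[(2R,4aR,8R,8aR)-8-hydroxy-4a,8-dimethyldecahydronaphthalen-2-yl]ethan-1-one | O[C@]1(C)CCC[C@]2(C)CC[C@@H](C(C)=O)C[C@H]21 | intermediate
8 | (1R,4aR,7R,8aR)-1,4a-dimethyl-7-(prop-1-en-2-yl)decahydronaphthalen-1-ol | O[C@]1(C)CCC[C@]2(C)CC[C@@H](C(C)=C)C[C@H]21 | intermediate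
9 | 3-bromo-4-fluorobenzaldehyde | O=Cc1ccc(F)c(Br)c1 | starting material
10 | 3-bromo-4-{[(1R,4aR,7R,8aR)-1,4a-dimethyl-7-(prop-1-en-2-yl)decahydronaphthalen-1-yl]oxy}benzaldehyde | O=Cc1ccc(O[C@]2(C)CCC[C@]3(C)CC[C@@H](C(C)=C)C[C@H]32)c(Br)c1 | intermediate
11 | 3-bromo-4-{[(1R,4aR,7R,8aR)-7-[1-(acetoxymercurio)-2-hydroxypropan-2-yl]-1,4a-dimethyldecahydronaphthalen-1-yl]oxy}benzaldehyde (both C11 epimers) | O=Cc1ccc(O[C@]2(C)CCC[C@]3(C)CC[C@@H](C(C)(O)C[Hg]OC(C)=O)C[C@H]32)c(Br)c1 | intermediate
12 | 2-[(2R,4aR,8R,8aR)-8-[2-bromo-4-(hydroxymethyl)phenoxy]-4a,8-dimethyldecahydronaphthalen-2-yl]propan-2-ol | OCc1ccc(O[C@]2(C)CCC[C@]3(C)CC[C@@H](C(C)(C)O)C[C@H]32)c(Br)c1 | intermediate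
13 | 2-[(2R,4aR,8R,8aR)-8-[2-bromo-4-(bromomethyl)phenoxy]-4a,8-dimethyldecahydronaphthalen-2-yl]propan-2-ol | BrCc1ccc(O[C@]2(C)CCC[C@]3(C)CC[C@@H](C(C)(C)O)C[C@H]32)c(Br)c1 | intermediate
14 | 2-[(2R,4aR,8R,8aR)-8-[2-bromo-4-(prop-2-en-1-yl)phenoxy]-4a,8-dimethyldecahydronaphthalen-2-yl]propan-2-ol | C=CCc1ccc(O[C@]2(C)CCC[C@]3(C)CC[C@@H](C(C)(C)O)C[C@H]32)c(Br)c1 | intermediate
15 | 2-allyl-4-bromophenol | C=CCc1cc(Br)ccc1O | starting material
16 | 2-(prop-2-en-1-yl)-4-(4,4,5,5-tetramethyl-1,3,2-dioxaborolan-2-yl)phenol | C=CCc1cc(B2OC(C)(C)C(C)(C)O2)ccc1O | intermediate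
17 | 2-[(2R,4aR,8R,8aR)-8-{[4'-hydroxy-3',5-di(prop-2-en-1-yl)-[1,1'-biphenyl]-2-yl]oxy}-4a,8-dimethyldecahydronaphthalen-2-yl]propan-2-ol | C=CCc1ccc(O[C@]2(C)CCC[C@]3(C)CC[C@@H](C(C)(C)O)C[C@H]32)c(-c2ccc(O)c(CC=C)c2)c1 | target

**Step count and risks**
Total step count: 10. Longest linear sequence: 9 steps (steps 1–8 and 10, from 1 to 17).

Steps most likely to fail:

1. Step 3 (Proposed new method). β-Scission of the tertiary alkoxyl radical, opening ring A at C4–C5, may outrun the 1,5-hydrogen transfer. This would lower the yield, and because the ring-opened radical is achiral and can re-add to the ketone, it could also erode the stereochemical purity. Addition of the oxygen radical to the enone is a second drain.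
   Fallback, from 2 back to 7, functionalizes the methyl group without an alkoxyl radical:
   - Aqueous HCl in THF hydrolyses 2 to 4-[(1R,2R)-2-hydroxy-2,6,6-trimethylcyclohexyl]butan-2-one F1.
   - The ketone is masked (1,2-bis(trimethylsilyloxy)ethane, Me3SiOTf cat., CH2Cl2, −78 °C; then K2CO3/MeOH) as the hydroxy dioxolane F2.
   - Et2SiH2 with [Ir(cod)OMe]2 gives the diethylhydrosilyl ether F3.
   - [Rh(cod)Cl]2/Xantphos with norbornene at 100 °C closes the oxasilinane F4 by intramolecular silylation of the δ C–H bond of the one methyl group that is cis to oxygen.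
   - Tamao–Fleming oxidation (H2O2, KHCO3, KF) gives the 1,4-diol F5.
   - PhOC(S)Cl/pyridine acylates the primary hydroxyl to the thionocarbonate F6.
   - PPTS in wet acetone frees the keto thionocarbonate F7.
   - Paraformaldehyde with diisopropylammonium trifluoroacetate in THF at 65 °C gives the α-methylene ketone F8.
   - Bu3SnH/AIBN in toluene at 110 °C (slow addition) generates the same C9 radical by Barton–McCombie C–O homolysis; 6-endo Giese cyclization and K2CO3/MeOH give 7.

2. Step 1. Enantiofacial control in the protonation–cyclization may be insufficient with a ketone as terminating group, or the cation may lose a proton to monocyclic dienes instead of being captured by oxygen.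
   Fallback, from 1 back to 2: cyclization with the achiral Lewis acid SnCl4 (CH2Cl2, −78 °C) gives 2 together with its mirror image, (4aS,8aS)-2,5,5,8a-tetramethyl-4a,5,6,7,8,8a-hexahydro-4H-chromene F9, which is removed by preparative chromatography on a chiral stationary phase.

3. Step 5. The hindered tertiary alkoxide may add reversibly to the aldehyde and enter hydride-transfer (Cannizzaro/Tishchenko-type) pathways while substitution at the bromine-flanked carbon stalls.
   Fallback, from 8 back to 10: substitution on 3-bromo-4-fluorobenzonitrile (KN(SiMe3)2, DMF, 0 to 25 °C), which has no carbonyl group, gives 3-bromo-4-{[(1R,4aR,7R,8aR)-1,4a-dimethyl-7-(prop-1-en-2-yl)decahydronaphthalen-1-yl]oxy}benzonitrile F10; iBu2AlH (toluene, −78 °C) and aqueous acidic work-up give 10.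

Further compounds
F1 | step 3 | 4-[(1R,2R)-2-hydroxy-2,6,6-trimethylcyclohexyl]butan-2-one | O[C@]1(C)CCCC(C)(C)[C@H]1CCC(C)=O
F2 | step 3 | (1R,2R)-1,3,3-trimethyl-2-[2-(2-methyl-1,3-dioxolan-2-yl)ethyl]cyclohexan-1-ol | O[C@]1(C)CCCC(C)(C)[C@H]1CCC1(C)OCCO1
F3 | step 3 | diethyl{[(1R,2R)-1,3,3-trimethyl-2-[2-(2-methyl-1,3-dioxolan-2-yl)ethyl]cyclohexyl]oxy}silane | CC[SiH](CC)O[C@]1(C)CCCC(C)(C)[C@H]1CCC1(C)OCCO1
F4 | step 3 | 3,3-diethyl-1,5-dimethyl-9-[2-(2-methyl-1,3-dioxolan-2-yl)ethyl]-2-oxa-3-silabicyclo[3.3.1]nonane (O–Si–CH2 bridge between C4 and C10, configuration of F2 retained) | CC[Si]1(CC)O[C@]2(C)CCC[C@](C)(C1)[C@H]2CCC3(C)OCCO3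
F5 | step 3 | (1R,2R,3S)-3-(hydroxymethyl)-1,3-dimethyl-2-[2-(2-methyl-1,3-dioxolan-2-yl)ethyl]cyclohexan-1-ol | O[C@]1(C)CCC[C@](C)(CO)[C@H]1CCC1(C)OCCO1
F6 | step 3 | O-{[(1S,2R,3R)-3-hydroxy-1,3-dimethyl-2-[2-(2-methyl-1,3-dioxolan-2-yl)ethyl]cyclohexyl]methyl} O-phenyl carbonothioate | O[C@]1(C)CCC[C@](C)(COC(=S)Oc2ccccc2)[C@H]1CCC1(C)OCCO1
F7 | step 3 | O-{[(1S,2R,3R)-3-hydroxy-1,3-dimethyl-2-(3-oxobutyl)cyclohexyl]methyl} O-phenyl carbonothioate | O[C@]1(C)CCC[C@](C)(COC(=S)Oc2ccccc2)[C@H]1CCC(C)=O
F8 | step 3 | O-{[(1S,2R,3R)-3-hydroxy-1,3-dimethyl-2-(2-methylidene-3-oxobutyl)cyclohexyl]methyl} O-phenyl carbonothioate | O[C@]1(C)CCC[C@](C)(COC(=S)Oc2ccccc2)[C@H]1CC(=C)C(C)=O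
F9 | step 1 | (4aS,8aS)-2,5,5,8a-tetramethyl-4a,5,6,7,8,8a-hexahydro-4H-chromene | O1[C@@]2(C)CCCC(C)(C)[C@@H]2CC=C1C
F10 | step 5 | 3-bromo-4-{[(1R,4aR,7R,8aR)-1,4a-dimethyl-7-(prop-1-en-2-yl)decahydronaphthalen-1-yl]oxy}benzonitrile | N#Cc1ccc(O[C@]2(C)CCC[C@]3(C)CC[C@@H](C(C)=C)C[C@H]32)c(Br)c1
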